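The bond between the exocyclic alkylidene CH on C3 of the γ-butyrolactone ring and the CH2 that leads to the side-chain carbinol is formed in the penultimate step. Both carbons are natural electrophiles: the CH is the β-carbon of the lactone enoate, and the CH2 lies next to a C–O carbon, where a carbanion would β-eliminate. A nickel-catalysed reductive cross-electrophile coupling unites them as an (E)-enol triflate (built on 2-deoxy-D-ribonolactone, which supplies C4 and C5) and a β-silyloxy primary bromide (from geraniol, stereocentre set by CBS reduction). It runs through an alkyl radical and carries the E geometry and all three stereocentres over. One desilylation finishes the synthesis.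

Key step: step 13

Remark: 2-deoxy-D-ribono-1,4-lactone and geraniol are taken as commercial; the sense of the CBS reduction in step 11 is assigned by the usual large/small model with the alkenyl group as the large substituent.

Step 1
Reactants: 1 2-deoxy-D-ribono-1,4-lactone
Product: 2 (4S,5R)-4-(triethylsilyloxy)-5-[(triethylsilyloxy)methyl]oxolan-2-one
Conditions: Et3SiCl, imidazole, DMF, 0 °C → rt
Reagents that add atoms: chlorotriethylsilane, CC[Si](Cl)(CC)CC
Why: Imidazole-mediated silyl ether formation caps both hydroxyl groups without touching either stereocentre.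

Step 2
Reactants: 2 bis-triethylsilyl ether
Product: 4 (2S,3S)-5-oxo-3-(triethylsilyloxy)oxolane-2-carbaldehyde, via primary alcohol 3 (not isolated)
Conditions: (COCl)2, DMSO, CH2Cl2, −78 → −40 °C; then Et3N, −78 → 0 °C
Reagents that add atoms: none
Why: Under Swern conditions only the primary triethylsilyl ether is cleaved and the freed alcohol is oxidised in the same flask (selective Swern oxidation of primary TES ethers), while the secondary silyl ether and the lactone stay intact and the cold work-up should limit epimerisation next to the aldehyde.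

Step 3
Reactants: 4 aldehyde
Product: 5 (4S,5R)-5-(2-methylprop-1-en-1-yl)-4-(triethylsilyloxy)oxolan-2-one
Conditions: i-PrPPh3I, n-BuLi, THF, 0 °C; then 4, −78 → 0 °C
Reagents that add atoms: isopropyltriphenylphosphonium iodide, CC(C)[P+](c1ccccc1)(c1ccccc1)c1ccccc1.[I-]
Why: Wittig olefination with the non-stabilised isopropylidene ylide at low temperature should convert the aldehyde faster than the lactone or the α-position of the aldehyde is deprotonated.

Step 4
Reactants: 5 isobutenyl lactone
Product: 6 (3Z,4S,5R)-3-(hydroxymethylidene)-5-(2-methylprop-1-en-1-yl)-4-(triethylsilyloxy)oxolan-2-one (enol form of the 3-formyl lactone)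
Conditions: LiN(SiMe3)2, THF, −78 °C; HCO2CH2CF3, −78 °C; AcOH, −78 °C
Reagents that add atoms: 2,2,2-trifluoroethyl formate, O=COCC(F)(F)F
Why: Crossed Claisen formylation of the lactone lithium enolate with an activated formate proceeds at −78 °C, where the β-silyloxy enolate should not eliminate, and the product is held as its enolate until the cold acidic quench.

Step 5
Reactants: 6 hydroxymethylidene lactone
Product: 7 [(E)-[(4S,5R)-5-(2-methylprop-1-en-1-yl)-2-oxo-4-(triethylsilyloxy)oxolan-3-ylidene]methyl] trifluoromethanesulfonate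
Conditions: Tf2O, i-Pr2NEt, CH2Cl2, −78 °C
Reagents that add atoms: trifluoromethanesulfonic anhydride, O=S(=O)(OS(=O)(=O)C(F)(F)F)C(F)(F)F
Why: O-sulfonylation of the non-chelated ammonium enolate, which should prefer the W-shaped geometry with the enolate oxygen turned away from the lactone carbonyl, is expected to give the (E)-enol triflate (stereoselective enol triflate formation from a β-dicarbonyl compound).

Step 6
Reactants: 8 geraniol
Product: 9 tert-butyl{[(2E)-3,7-dimethylocta-2,6-dien-1-yl]oxy}dimethylsilane
Conditions: t-BuMe2SiCl, imidazole, CH2Cl2, rt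
Reagents that add atoms: tert-butylchlorodimethylsilane, CC(C)(C)[Si](C)(C)Cl
Why: Standard silylation protects the primary allylic alcohol as an ether that is inert to zerovalent nickel, unlike an allylic acetate.

Step 7
Reactants: 9 geranyl silyl ether
Product: 10 (2E,6E)-8-[(tert-butyldimethylsilyl)oxy]-2,6-dimethylocta-2,6-dien-1-ol
Conditions: SeO2 (cat.), t-BuOOH, salicylic acid (cat.), CH2Cl2, 0 °C → rt
Reagents that add atoms: selenium dioxide, O=[Se]=O; tert-butyl hydroperoxide, CC(C)(C)OO
Why: The Riley allylic oxidation (ene reaction, then [2,3]-sigmatropic shift) should select the (E)-methyl group of the more electron-rich terminal trisubstituted alkene and keep the E geometry.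

Step 8
Reactants: 10 allylic alcohol
Product: 11 (2E,6E)-8-[(tert-butyldimethylsilyl)oxy]-2,6-dimethylocta-2,6-dienal
Conditions: MnO2, CH2Cl2, rt
Reagents that add atoms: none
Why: MnO2 oxidises the primary allylic alcohol to the enal without alkene isomerisation, and any enal already formed in step 7 converges here.

Step 9
Reactants: 11 enal
Product: 12 rac-(3E,7E)-1-bromo-9-[(tert-butyldimethylsilyl)oxy]-3,7-dimethylnona-3,7-dien-2-ol
Conditions: CH2Br2, n-BuLi, THF, −78 °C (in situ); AcOH, −78 °C
Reagents that add atoms: dibromomethane, BrCBr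
Why: Bromine–lithium exchange in the presence of the enal gives bromomethyllithium, which adds 1,2 to the aldehyde (halomethyllithium addition), and the cold acidic quench should stop the alkoxide from closing to the epoxide.

Step 10
Reactants: 12 racemic bromohydrin
Product: 13 (3E,7E)-1-bromo-9-[(tert-butyldimethylsilyl)oxy]-3,7-dimethylnona-3,7-dien-2-one
Conditions: Dess–Martin periodinane, CH2Cl2, 0 °C → rt
Reagents that add atoms: none
Why: Dess–Martin oxidation of the secondary allylic alcohol runs without base, so the α-bromo ketone and the silyl ether should survive.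

Step 11
Reactants: 13 α-bromo enone
Product: 14 (2S,3E,7E)-1-bromo-9-[(tert-butyldimethylsilyl)oxy]-3,7-dimethylnona-3,7-dien-2-ol
Conditions: (S)-2-methyl-CBS-oxazaborolidine (20 mol %), catecholborane, toluene, −78 °C
Reagents that add atoms: none
Why: Corey–Bakshi–Shibata reduction with the α-methylalkenyl group as the large and CH2Br as the small substituent should deliver hydride to the face that gives the (S)-bromohydrin, and catecholborane at −78 °C avoids hydroboration and 1,4-reduction.

Step 12
Reactants: 14 (S)-bromohydrin
Product: 15 triethyl{[(2S,3E,7E)-1-bromo-9-[(tert-butyldimethylsilyl)oxy]-3,7-dimethylnona-3,7-dien-2-yl]oxy}silane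
Conditions: Et3SiOTf, 2,6-lutidine, CH2Cl2, −78 °C
Reagents that add atoms: triethylsilyl trifluoromethanesulfonate, CC[Si](CC)(CC)OS(=O)(=O)C(F)(F)F
Why: Silylation with the silyl triflate and a hindered pyridine at −78 °C should be much faster than epoxide closure of the bromohydrin.

Step 13
Reactants: 7 (E)-enol triflate; 15 (S)-β-silyloxy primary bromide
Product: 16 (3E,4S,5R)-3-[(3R,4E,8E)-10-[(tert-butyldimethylsilyl)oxy]-4,8-dimethyl-3-(triethylsilyloxy)deca-4,8-dien-1-ylidene]-5-(2-methylprop-1-en-1-yl)-4-(triethylsilyloxy)oxolan-2-one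
Conditions: NiBr2·(MeOCH2CH2OMe) (10 mol %), 4,4′-di-tert-butyl-2,2′-bipyridine (12 mol %), Zn, NaI (0.5 equiv), DMA, 25 °C
Reagents that add atoms: none
Why: Zerovalent nickel (from NiBr2 and Zn) should insert into the alkenyl C–OTf bond of 7 with retention, the resulting alkenylnickel species captures the primary radical that monovalent nickel generates from bromide 15 by bromine abstraction, and reductive elimination from trivalent nickel forms the C(sp2)–C(sp3) bond while Zn returns the catalyst. The closest known reaction type is the nickel-catalysed reductive cross-electrophile coupling of alkenyl bromides or triflates with primary alkyl halides. No ring is closed and no stereocentre is formed; the two lactone centres (4S,5R) and the silyloxy-bearing centre of 15 are spectators and are carried over unchanged. The step needs cross- over homo-coupling, which rests on the two different activation modes (two-electron oxidative addition at the sp2 C–O bond, halogen-atom abstraction at the sp3 C–Br bond), and retention of the E geometry, which rests on the configurational stability of the alkenylnickel intermediate at 25 °C. Making the CH2 carbon a radical and not a carbanion keeps the β-silyloxy group in place, since an organolithium or Grignard reagent at this carbon would expel silanolate.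

Step 14
Reactants: 16 tris-silyl ether
Product: 17 (3E,4S,5R)-3-[(3R,4E,8E)-3,10-dihydroxy-4,8-dimethyldeca-4,8-dien-1-ylidene]-4-hydroxy-5-(2-methylprop-1-en-1-yl)oxolan-2-one (CNP0209732.2)
Conditions: HF·pyridine, pyridine, THF, 0 °C → rt
Reagents that add atoms: none
Why: Buffered fluoride-mediated desilylation removes both triethylsilyl groups and the tert-butyldimethylsilyl group and should leave the lactone, the allylic alcohols and the alkylidene geometry untouched.

Compound list
1 | 2-deoxy-D-ribono-1,4-lactone, (4S,5R)-4-hydroxy-5-(hydroxymethyl)oxolan-2-one | OC[C@H]1OC(=O)C[C@@H]1O | starting material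
2 | (4S,5R)-4-(triethylsilyloxy)-5-[(triethylsilyloxy)methyl]oxolan-2-one | CC[Si](CC)(CC)OC[C@H]1OC(=O)C[C@@H]1O[Si](CC)(CC)CC | intermediate
3 | (4S,5R)-5-(hydroxymethyl)-4-(triethylsilyloxy)oxolan-2-one | OC[C@H]1OC(=O)C[C@@H]1O[Si](CC)(CC)CC | intermediate (not isolated)
4 | (2S,3S)-5-oxo-3-(triethylsilyloxy)oxolane-2-carbaldehyde | O=C[C@H]1OC(=O)C[C@@H]1O[Si](CC)(CC)CC | intermediate
5 | (4S,5R)-5-(2-methylprop-1-en-1-yl)-4-(triethylsilyloxy)oxolan-2-one | CC(C)=C[C@H]1OC(=O)C[C@@H]1O[Si](CC)(CC)CC | intermediate
6 | (3Z,4S,5R)-3-(hydroxymethylidene)-5-(2-methylprop-1-en-1-yl)-4-(triethylsilyloxy)oxolan-2-one | CC(C)=C[C@H]1OC(=O)/C(=C\O)[C@@H]1O[Si](CC)(CC)CC | intermediate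
7 | [(E)-[(4S,5R)-5-(2-methylprop-1-en-1-yl)-2-oxo-4-(triethylsilyloxy)oxolan-3-ylidene]methyl] trifluoromethanesulfonate | CC(C)=C[C@H]1OC(=O)/C(=C/OS(=O)(=O)C(F)(F)F)[C@@H]1O[Si](CC)(CC)CC | intermediate
8 | geraniol, (2E)-3,7-dimethylocta-2,6-dien-1-ol | CC(C)=CCC/C(C)=C/CO | starting material
9 | tert-butyl{[(2E)-3,7-dimethylocta-2,6-dien-1-yl]oxy}dimethylsilane | CC(C)=CCC/C(C)=C/CO[Si](C)(C)C(C)(C)C | intermediate
10 | (2E,6E)-8-[(tert-butyldimethylsilyl)oxy]-2,6-dimethylocta-2,6-dien-1-ol | OC/C(C)=C/CC/C(C)=C/CO[Si](C)(C)C(C)(C)C | intermediate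
11 | (2E,6E)-8-[(tert-butyldimethylsilyl)oxy]-2,6-dimethylocta-2,6-dienal | O=C/C(C)=C/CC/C(C)=C/CO[Si](C)(C)C(C)(C)C | intermediate
12 | rac-(3E,7E)-1-bromo-9-[(tert-butyldimethylsilyl)oxy]-3,7-dimethylnona-3,7-dien-2-ol | BrCC(O)/C(C)=C/CC/C(C)=C/CO[Si](C)(C)C(C)(C)C | intermediate
13 | (3E,7E)-1-bromo-9-[(tert-butyldimethylsilyl)oxy]-3,7-dimethylnona-3,7-dien-2-one | BrCC(=O)/C(C)=C/CC/C(C)=C/CO[Si](C)(C)C(C)(C)C | intermediate
14 | (2S,3E,7E)-1-bromo-9-[(tert-butyldimethylsilyl)oxy]-3,7-dimethylnona-3,7-dien-2-ol | BrC[C@@H](O)/C(C)=C/CC/C(C)=C/CO[Si](C)(C)C(C)(C)C | intermediate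
15 | triethyl{[(2S,3E,7E)-1-bromo-9-[(tert-butyldimethylsilyl)oxy]-3,7-dimethylnona-3,7-dien-2-yl]oxy}silane | BrC[C@@H](O[Si](CC)(CC)CC)/C(C)=C/CC/C(C)=C/CO[Si](C)(C)C(C)(C)C | intermediate
16 | (3E,4S,5R)-3-[(3R,4E,8E)-10-[(tert-butyldimethylsilyl)oxy]-4,8-dimethyl-3-(triethylsilyloxy)deca-4,8-dien-1-ylidene]-5-(2-methylprop-1-en-1-yl)-4-(triethylsilyloxy)oxolan-2-one | CC(C)=C[C@H]1OC(=O)/C(=C/C[C@@H](O[Si](CC)(CC)CC)/C(C)=C/CC/C(C)=C/CO[Si](C)(C)C(C)(C)C)[C@@H]1O[Si](CC)(CC)CC | intermediate
17 | (3E,4S,5R)-3-[(3R,4E,8E)-3,10-dihydroxy-4,8-dimethyldeca-4,8-dien-1-ylidene]-4-hydroxy-5-(2-methylprop-1-en-1-yl)oxolan-2-one | CC(C)=C[C@H]1OC(=O)/C(=C/C[C@@H](O)/C(C)=C/CC/C(C)=C/CO)[C@@H]1O | target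

Total step count: 14. Longest linear sequence: 9 steps (steps 6 to 14, from geraniol); the lactone branch (steps 1 to 5) joins at step 13.

Steps most likely to fail

Step 13. The primary radical from 15 is homoallylic and may undergo a 1,2-vinyl shift (3-exo closure onto the neighbouring trisubstituted alkene and reopening to the α-silyloxy radical) before nickel captures it. Reductive dimerisation of 7, loss of alkene geometry at the alkenylnickel stage, or insertion of zerovalent nickel into the allylic C5–O bond of the lactone may also compete. The fallback forms the same bond by a Negishi coupling, without a freely diffusing radical. It sets out from 15: NaI in acetone at 50 °C (Finkelstein exchange) should give the primary iodide F1, and Zn dust with LiCl in THF at 25 °C should insert to give the alkylzinc iodide F2, which is kept at or below 25 °C to suppress β-elimination of the silyloxy group. Coupling of F2 with 7 under Pd(OAc)2 and SPhos in THF at 25 °C returns to the route at 16.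

Step 5. Sulfonylation may take place on the chelated, U-shaped enolate and give the Z-triflate or a mixture, or the amine may trigger β-elimination of the silyloxy group. The fallback sets out from 6 and changes both the leaving group and the sulfonyl-transfer agent: TsCl with N-methylimidazole and Et3N in MeCN at 0 °C, a protocol that transfers the sulfonyl group from an N-sulfonylimidazolium ion to the non-chelated enolate and is used for (E)-enol tosylates of α-formyl esters, should give the (E)-enol tosylate F4. F4 then takes the place of 7 in the nickel coupling of step 13 with 15 (NaI raised to 1 equiv) and returns to the route at 16.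

Step 3. The basic ylide may epimerise the aldehyde carbon or eliminate the β-silyloxy group from the aldehyde or from the lactone enolate before olefination. The fallback sets out from 4 and avoids basic reagents: Takai–Lombardo methylenation (CH2Br2, Zn, TiCl4, THF/CH2Cl2, 0 °C) should give the 5-vinyl lactone F3, and cross-metathesis of F3 with 2-methyl-2-butene (second-generation Grubbs catalyst, CH2Cl2, 40 °C) returns to the route at 5.

Further compounds
F1 | step 13 | triethyl{[(2S,3E,7E)-9-[(tert-butyldimethylsilyl)oxy]-1-iodo-3,7-dimethylnona-3,7-dien-2-yl]oxy}silane | IC[C@@H](O[Si](CC)(CC)CC)/C(C)=C/CC/C(C)=C/CO[Si](C)(C)C(C)(C)C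
F2 | step 13 | [(2S,3E,7E)-9-[(tert-butyldimethylsilyl)oxy]-3,7-dimethyl-2-(triethylsilyloxy)nona-3,7-dien-1-yl]zinc iodide | I[Zn]C[C@@H](O[Si](CC)(CC)CC)/C(C)=C/CC/C(C)=C/CO[Si](C)(C)C(C)(C)C
F3 | step 3 | (4S,5R)-5-ethenyl-4-(triethylsilyloxy)oxolan-2-one | C=C[C@H]1OC(=O)C[C@@H]1O[Si](CC)(CC)CC
F4 | step 5 | [(E)-[(4S,5R)-5-(2-methylprop-1-en-1-yl)-2-oxo-4-(triethylsilyloxy)oxolan-3-ylidene]methyl] 4-methylbenzenesulfonate | CC(C)=C[C@H]1OC(=O)/C(=C/OS(=O)(=O)c2ccc(C)cc2)[C@@H]1O[Si](CC)(CC)CC
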